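**Retrosynthetic overview** (C1–C15 = target chain, numbered from the alkyne end)
1. Both C–Br bonds are made by SN2 inversion of carbinols: C9 at the alkyne stage, C13 in the last step. The (3Z)-enyne comes from a Z-selective enyne cross-metathesis on a C6 allyl group, and the (11Z)-alkene from semi-hydrogenation of a C11–C12 alkyne.
2. Key disconnection is C10–C11, not a ring C–O bond: a tin acetylide is added to a furanosyl 1,2-diacetate, and the C9 acetate directs it 1,2-trans. A 5-endo bromo-etherification is avoided because it would be expected to put Br cis to the C7 chain.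
3. The only ring (the oxolane) is formed once, early, as a de novo 3-deoxyfuranose by transacetalisation of an acyclic anti-1,3-diol dimethyl acetal.
4. C6–Cl, C7–O and C9–O are set in the first three steps: organocatalytic α-chlorination of pent-4-enal, Cornforth-selective aldol with 1,1-dimethoxyacetone, and 1,3-anti reduction. The chlorine is carried through from step 1.

Assumption: (2S,5S)-2,5-diphenylpyrrolidine is taken as the catalyst antipode that gives (R)-2-chloroaldehydes with NCS (the mirror-image catalyst is used if the sense is opposite), and (3S)-pent-1-yn-3-ol is taken as a commercial single enantiomer.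

**Route**

Step 1
Reactants: 1 pent-4-enal
Product: 2 (2R)-2-chloropent-4-enal
Conditions: NCS (1.3 equiv), (2S,5S)-2,5-diphenylpyrrolidine (10 mol%), CH2Cl2, rt; used as a filtered pentane solution
Reagents that add atoms: N-chlorosuccinimide, O=C1CCC(=O)N1Cl
Why: Enamine-catalysed electrophilic α-chlorination (organocatalysis) chlorinates one face of the C2-symmetric pyrrolidine enamine, which sets C6 as R and leaves the allyl group untouched.

Step 2
Reactants: 2 (2R)-2-chloropent-4-enal; 3 1,1-dimethoxypropan-2-one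
Product: 5 (4S,5R)-5-chloro-4-hydroxy-1,1-dimethoxyoct-7-en-2-one, via lithium enolate 4 (not isolated)
Conditions: 3, LiN(i-Pr)2, THF, −78 °C; then 2, −78 °C; AcOH quench at −78 °C
Reagents that add atoms: none
Why: Lithium-enolate aldol addition to an α-chloroaldehyde follows the Cornforth model, so the new carbinol C7 (C4 of 5) forms anti to the C–Cl bond, and the cold acid quench prevents epoxide closure.

Step 3
Reactants: 5 (4S,5R)-5-chloro-4-hydroxy-1,1-dimethoxyoct-7-en-2-one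
Product: 6 (2S,4S,5R)-5-chloro-1,1-dimethoxyoct-7-ene-2,4-diol
Conditions: Me4NBH(OAc)3, MeCN/AcOH (1:1), −30 °C
Reagents that add atoms: none
Why: Evans–Saksena reduction, in which the boron-bound C7 alkoxide delivers hydride intramolecularly to the ketone, gives the 1,3-anti diol and so sets C9 (C2 of 6) as S.

Step 4
Reactants: 6 (2S,4S,5R)-5-chloro-1,1-dimethoxyoct-7-ene-2,4-diol
Product: 8 (3S,5S)-5-[(1R)-1-chlorobut-3-en-1-yl]oxolane-2,3-diyl diacetate (anomer mixture), via methyl furanoside 7 (not isolated)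
Conditions: TsOH·H2O (5 mol%), CH2Cl2, 5 Å MS, rt; then Ac2O, AcOH, H2SO4 (cat.), 0 °C
Reagents that add atoms: acetic anhydride, CC(=O)OC(C)=O
Why: Acid-catalysed transacetalisation closes the only ring through the C7 hydroxyl (the C9 hydroxyl could only give a three-membered ring), and acetolysis then exchanges OMe for OAc and acetylates the C9 hydroxyl without touching C6, C7 or C9.

Step 5
Reactants: 9 (3S)-pent-1-yn-3-ol
Product: 10 tert-butyl(dimethyl)[(3S)-pent-1-yn-3-yloxy]silane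
Conditions: t-BuMe2SiCl, imidazole, DMF, rt
Reagents that add atoms: tert-butyl(chloro)dimethylsilane, CC(C)(C)[Si](C)(C)Cl
Why: Standard silyl ether formation at the propargylic hydroxyl, with no change at the stereocentre (the future C13).

Step 6
Reactants: 10 tert-butyl(dimethyl)[(3S)-pent-1-yn-3-yloxy]silane
Product: 12 tributyl[(3S)-3-{[tert-butyl(dimethyl)silyl]oxy}pent-1-yn-1-yl]stannane, via lithium acetylide 11 (not isolated)
Conditions: n-BuLi, THF, −78 °C; then Bu3SnCl, −78 °C to rt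
Reagents that add atoms: tributyltin chloride, CCCC[Sn](Cl)(CCCC)CCCC
Why: Deprotonation of the terminal alkyne and lithium-to-tin transmetallation give a storable tin acetylide that reacts with oxocarbenium ions but not with esters.

Step 7
Reactants: 8 (3S,5S)-5-[(1R)-1-chlorobut-3-en-1-yl]oxolane-2,3-diyl diacetate; 12 tributyl[(3S)-3-{[tert-butyl(dimethyl)silyl]oxy}pent-1-yn-1-yl]stannane
Product: 13 (2R,3S,5S)-2-[(3S)-3-{[tert-butyl(dimethyl)silyl]oxy}pent-1-yn-1-yl]-5-[(1R)-1-chlorobut-3-en-1-yl]oxolan-3-yl acetate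
Conditions: Me3SiOTf (1.5 equiv), 12 (1.5 equiv), CH2Cl2, 4 Å MS, −40 to 0 °C
Reagents that add atoms: none
Why: Lewis-acid C-glycosylation with neighbouring-group participation, in which the C9 acetate shields its own face of the anomeric cation so the tin acetylide adds anti to it and to the C7 chain, setting C10 as R (2,3-trans), as in nucleoside syntheses from 3-deoxyfuranosyl 1,2-diacetates.

Step 8
Reactants: 13 (2R,3S,5S)-2-[(3S)-3-{[tert-butyl(dimethyl)silyl]oxy}pent-1-yn-1-yl]-5-[(1R)-1-chlorobut-3-en-1-yl]oxolan-3-yl acetate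
Product: 14 (2R,3S,5S)-2-[(3S)-3-{[tert-butyl(dimethyl)silyl]oxy}pent-1-yn-1-yl]-5-[(1R)-1-chlorobut-3-en-1-yl]oxolan-3-ol
Conditions: K2CO3 (0.2 equiv), MeOH, 0 °C
Reagents that add atoms: none
Why: Zemplén-type transesterification frees the C9 hydroxyl, and the silyl ether, the chloride and the alkyne are stable to catalytic carbonate in methanol at 0 °C.

Step 9
Reactants: 14 (2R,3S,5S)-2-[(3S)-3-{[tert-butyl(dimethyl)silyl]oxy}pent-1-yn-1-yl]-5-[(1R)-1-chlorobut-3-en-1-yl]oxolan-3-ol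
Product: 15 {[(3S)-1-[(2R,3R,5S)-3-bromo-5-[(1R)-1-chlorobut-3-en-1-yl]oxolan-2-yl]pent-1-yn-3-yl]oxy}(tert-butyl)dimethylsilane
Conditions: CBr4, P(n-Oct)3, toluene, 70 °C
Reagents that add atoms: carbon tetrabromide, BrC(Br)(Br)Br
Why: Appel-type bromination (oxyphosphonium formation, then SN2 attack by bromide) inverts C9 to R and places bromine cis to the slim alkynyl group, as in 3′-inversions of 2′-deoxynucleosides.

Step 10
Reactants: 15 {[(3S)-1-[(2R,3R,5S)-3-bromo-5-[(1R)-1-chlorobut-3-en-1-yl]oxolan-2-yl]pent-1-yn-3-yl]oxy}(tert-butyl)dimethylsilane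
Product: 16 {[(1Z,3S)-1-[(2R,3R,5S)-3-bromo-5-[(1R)-1-chlorobut-3-en-1-yl]oxolan-2-yl]pent-1-en-3-yl]oxy}(tert-butyl)dimethylsilane
Conditions: H2 (1 atm, stopped at 1.0 equiv), Pd/CaCO3 poisoned with Pb(OAc)2 (Lindlar-type), quinoline, EtOAc, rt
Reagents that add atoms: none
Why: Lindlar-type semi-hydrogenation adds H2 syn to the alkyne to give the (11Z)-alkene, and the poisoned catalyst spares the terminal alkene and the C–Br and C–Cl bonds when stopped after one equivalent.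

Step 11
Reactants: 17 ethynyltri(propan-2-yl)silane; 18 bromoethene
Product: 19 (but-3-en-1-yn-1-yl)tri(propan-2-yl)silane
Conditions: PdCl2(PPh3)2 (2 mol%), CuI (4 mol%), i-Pr2NH, THF, 0 °C to rt
Reagents that add atoms: none
Why: Sonogashira coupling of a vinyl bromide with a terminal alkyne gives the conjugated enyne partner.

Step 12
Reactants: 16 {[(1Z,3S)-1-[(2R,3R,5S)-3-bromo-5-[(1R)-1-chlorobut-3-en-1-yl]oxolan-2-yl]pent-1-en-3-yl]oxy}(tert-butyl)dimethylsilane; 19 (but-3-en-1-yn-1-yl)tri(propan-2-yl)silane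
Product: 20 {[(1Z,3S)-1-[(2R,3R,5S)-3-bromo-5-[(1R,3Z)-1-chloro-6-[tri(propan-2-yl)silyl]hex-3-en-5-yn-1-yl]oxolan-2-yl]pent-1-en-3-yl]oxy}(tert-butyl)dimethylsilane
Conditions: 19 (4 equiv), RuCl2(=CHPh)(H2IMes)(PCy3) (second-generation Grubbs catalyst, 10 mol%), CH2Cl2, 40 °C
Reagents that add atoms: none
Why: Olefin cross-metathesis between the terminal alkene and a silyl-capped conjugated enyne, which with this catalyst is known to favour the (Z)-enyne, while the hindered C11=C12 alkene does not take part.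

Step 13
Reactants: 20 {[(1Z,3S)-1-[(2R,3R,5S)-3-bromo-5-[(1R,3Z)-1-chloro-6-[tri(propan-2-yl)silyl]hex-3-en-5-yn-1-yl]oxolan-2-yl]pent-1-en-3-yl]oxy}(tert-butyl)dimethylsilane
Product: 21 (1Z,3S)-1-[(2R,3R,5S)-3-bromo-5-[(1R,3Z)-1-chlorohex-3-en-5-yn-1-yl]oxolan-2-yl]pent-1-en-3-ol
Conditions: Bu4NF, AcOH (1:1, 3 equiv), THF, 0 °C to rt
Reagents that add atoms: none
Why: Fluoride-mediated desilylation cleaves both the alkynyl C–Si bond and the allylic silyl ether, and the acetic acid buffer suppresses E2 loss of HBr.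

Step 14
Reactants: 21 (1Z,3S)-1-[(2R,3R,5S)-3-bromo-5-[(1R,3Z)-1-chlorohex-3-en-5-yn-1-yl]oxolan-2-yl]pent-1-en-3-ol
Product: 22 (2R,3R,5S)-3-bromo-2-[(1Z,3R)-3-bromopent-1-en-1-yl]-5-[(1R,3Z)-1-chlorohex-3-en-5-yn-1-yl]oxolane (CNP0136321.2)
Conditions: CBr4, PPh3, 2,6-di-tert-butylpyridine, CH2Cl2, 0 °C
Reagents that add atoms: carbon tetrabromide, BrC(Br)(Br)Br
Why: The Appel reaction on the allylic alcohol proceeds by SN2 displacement with inversion (13S to 13R) at low temperature, as used for allylic bromides of related Laurencia ethers.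

**Compound list**

1 | pent-4-enal | C=CCCC=O | starting material
2 | (2R)-2-chloropent-4-enal | C=CC[C@@H](Cl)C=O | intermediate
3 | 1,1-dimethoxypropan-2-one | CC(=O)C(OC)OC | starting material
4 | lithium 3,3-dimethoxyprop-1-en-2-olate (lithium enolate) | [Li+].[O-]C(=C)C(OC)OC | intermediate
5 | (4S,5R)-5-chloro-4-hydroxy-1,1-dimethoxyoct-7-en-2-one | C=CC[C@@H](Cl)[C@@H](O)CC(=O)C(OC)OC | intermediate
6 | (2S,4S,5R)-5-chloro-1,1-dimethoxyoct-7-ene-2,4-diol | C=CC[C@@H](Cl)[C@@H](O)C[C@H](O)C(OC)OC | intermediate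
7 | (3S,5S)-5-[(1R)-1-chlorobut-3-en-1-yl]-2-methoxyoxolan-3-ol (methyl furanoside, anomer mixture) | C=CC[C@@H](Cl)[C@@H]1C[C@H](O)C(OC)O1 | intermediate
8 | (3S,5S)-5-[(1R)-1-chlorobut-3-en-1-yl]oxolane-2,3-diyl diacetate (anomer mixture) | C=CC[C@@H](Cl)[C@@H]1C[C@H](OC(C)=O)C(OC(C)=O)O1 | intermediate
9 | (3S)-pent-1-yn-3-ol | CC[C@H](O)C#C | starting material
10 | tert-butyl(dimethyl)[(3S)-pent-1-yn-3-yloxy]silane | CC[C@H](O[Si](C)(C)C(C)(C)C)C#C | intermediate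
11 | lithium (3S)-3-{[tert-butyl(dimethyl)silyl]oxy}pent-1-yn-1-ide (lithium acetylide) | CC[C@H](O[Si](C)(C)C(C)(C)C)C#C[Li] | intermediate
12 | tributyl[(3S)-3-{[tert-butyl(dimethyl)silyl]oxy}pent-1-yn-1-yl]stannane | CC[C@H](O[Si](C)(C)C(C)(C)C)C#C[Sn](CCCC)(CCCC)CCCC | intermediate
13 | (2R,3S,5S)-2-[(3S)-3-{[tert-butyl(dimethyl)silyl]oxy}pent-1-yn-1-yl]-5-[(1R)-1-chlorobut-3-en-1-yl]oxolan-3-yl acetate | C=CC[C@@H](Cl)[C@@H]1C[C@H](OC(C)=O)[C@@H](C#C[C@@H](O[Si](C)(C)C(C)(C)C)CC)O1 | intermediate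
14 | (2R,3S,5S)-2-[(3S)-3-{[tert-butyl(dimethyl)silyl]oxy}pent-1-yn-1-yl]-5-[(1R)-1-chlorobut-3-en-1-yl]oxolan-3-ol | C=CC[C@@H](Cl)[C@@H]1C[C@H](O)[C@@H](C#C[C@@H](O[Si](C)(C)C(C)(C)C)CC)O1 | intermediate
15 | {[(3S)-1-[(2R,3R,5S)-3-bromo-5-[(1R)-1-chlorobut-3-en-1-yl]oxolan-2-yl]pent-1-yn-3-yl]oxy}(tert-butyl)dimethylsilane | C=CC[C@@H](Cl)[C@@H]1C[C@@H](Br)[C@@H](C#C[C@@H](O[Si](C)(C)C(C)(C)C)CC)O1 | intermediate
16 | {[(1Z,3S)-1-[(2R,3R,5S)-3-bromo-5-[(1R)-1-chlorobut-3-en-1-yl]oxolan-2-yl]pent-1-en-3-yl]oxy}(tert-butyl)dimethylsilane | C=CC[C@@H](Cl)[C@@H]1C[C@@H](Br)[C@@H](/C=C\[C@@H](O[Si](C)(C)C(C)(C)C)CC)O1 | intermediate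
17 | ethynyltri(propan-2-yl)silane | C#C[Si](C(C)C)(C(C)C)C(C)C | starting material
18 | bromoethene | C=CBr | starting material
19 | (but-3-en-1-yn-1-yl)tri(propan-2-yl)silane | C=CC#C[Si](C(C)C)(C(C)C)C(C)C | intermediate
20 | {[(1Z,3S)-1-[(2R,3R,5S)-3-bromo-5-[(1R,3Z)-1-chloro-6-[tri(propan-2-yl)silyl]hex-3-en-5-yn-1-yl]oxolan-2-yl]pent-1-en-3-yl]oxy}(tert-butyl)dimethylsilane | CC(C)[Si](C(C)C)(C(C)C)C#C/C=C\C[C@@H](Cl)[C@@H]1C[C@@H](Br)[C@@H](/C=C\[C@@H](O[Si](C)(C)C(C)(C)C)CC)O1 | intermediate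
21 | (1Z,3S)-1-[(2R,3R,5S)-3-bromo-5-[(1R,3Z)-1-chlorohex-3-en-5-yn-1-yl]oxolan-2-yl]pent-1-en-3-ol | C#C/C=C\C[C@@H](Cl)[C@@H]1C[C@@H](Br)[C@@H](/C=C\[C@@H](O)CC)O1 | intermediate
22 | (2R,3R,5S)-3-bromo-2-[(1Z,3R)-3-bromopent-1-en-1-yl]-5-[(1R,3Z)-1-chlorohex-3-en-5-yn-1-yl]oxolane | C#C/C=C\C[C@@H](Cl)[C@@H]1C[C@@H](Br)[C@@H](/C=C\[C@H](Br)CC)O1 | target

**Step count**

Total step count: 14. Longest linear sequence: 11 steps (steps 1, 2, 3, 4, 7, 8, 9, 10, 12, 13, 14).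

**The three steps most likely to fail, with fallbacks**

Step 7 (C-alkynylation). The tin acetylide may attack the carbon of the participating acetate (giving an orthoester-type ketal) or react sluggishly. The fallback sets out from 6 and comes back at 14. Aqueous acid (1 M HCl, THF, 40 °C) hydrolyses the acetal of 6 to (3S,5S)-5-[(1R)-1-chlorobut-3-en-1-yl]oxolane-2,3-diol F1. Ag2CO3 on Celite (benzene, reflux) oxidises only the lactol, giving (3S,5S)-5-[(1R)-1-chlorobut-3-en-1-yl]-3-hydroxyoxolan-2-one F2. Et3SiCl and imidazole give (3S,5S)-5-[(1R)-1-chlorobut-3-en-1-yl]-3-[(triethylsilyl)oxy]oxolan-2-one F3. Lithium acetylide 11 (THF, −78 °C) adds to the lactone to give (3S,5S)-2-[(3S)-3-{[tert-butyl(dimethyl)silyl]oxy}pent-1-yn-1-yl]-5-[(1R)-1-chlorobut-3-en-1-yl]-3-[(triethylsilyl)oxy]oxolan-2-ol F4. Et3SiH with BF3·OEt2 (CH2Cl2, −78 °C) reduces the alkynyl oxocarbenium ion with hydride entering cis to the C9 oxygen (stereoelectronically controlled inside attack, as for ribonolactone-derived C-glycosides), so the alkynyl group again ends trans to it in tert-butyl{[(3S)-1-[(2R,3S,5S)-5-[(1R)-1-chlorobut-3-en-1-yl]-3-[(triethylsilyl)oxy]oxolan-2-yl]pent-1-yn-3-yl]oxy}dimethylsilane F5. PPTS in MeOH then removes the triethylsilyl ether selectively and delivers 14.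

Step 9 (inversion at C9). SN2 on the ring carbinol next to C10 can be slow and can lose out to elimination towards the enol ether. The fallback sets out from 14 and comes back at 15. ClCH2SO2Cl and 2,6-lutidine (CH2Cl2, 0 °C) give the isolable sulfonate (2R,3S,5S)-2-[(3S)-3-{[tert-butyl(dimethyl)silyl]oxy}pent-1-yn-1-yl]-5-[(1R)-1-chlorobut-3-en-1-yl]oxolan-3-yl chloromethanesulfonate F6. LiBr in DMF at 40 °C then displaces it with inversion under non-basic, phosphine-free conditions to give 15.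

Step 12 (Z-selective enyne cross-metathesis). The Z/E ratio may be modest and the isomers hard to separate. The fallback sets out from 16 and comes back at 20. OsO4 (cat.) with NMO (acetone/H2O, 0 °C) dihydroxylates only the unhindered terminal alkene, giving (4R)-4-[(2S,4R,5R)-4-bromo-5-[(1Z,3S)-3-{[tert-butyl(dimethyl)silyl]oxy}pent-1-en-1-yl]oxolan-2-yl]-4-chlorobutane-1,2-diol F7. NaIO4 cleaves it to (3R)-3-[(2S,4R,5R)-4-bromo-5-[(1Z,3S)-3-{[tert-butyl(dimethyl)silyl]oxy}pent-1-en-1-yl]oxolan-2-yl]-3-chloropropanal F8, which is used at once and cold because it is a β-chloro aldehyde. Stork–Zhao olefination ((iodomethyl)triphenylphosphonium iodide, NaN(SiMe3)2, THF/DMPU, −78 °C) gives {[(1Z,3S)-1-[(2R,3R,5S)-3-bromo-5-[(1R,3Z)-1-chloro-4-iodobut-3-en-1-yl]oxolan-2-yl]pent-1-en-3-yl]oxy}(tert-butyl)dimethylsilane F9. Sonogashira coupling of F9 with 17 (Pd(PPh3)4, CuI, Et2NH, rt) gives 20 with the Z geometry fixed by the vinyl iodide.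

**Further compounds**

F1 | step 7 | (3S,5S)-5-[(1R)-1-chlorobut-3-en-1-yl]oxolane-2,3-diol | C=CC[C@@H](Cl)[C@@H]1C[C@H](O)C(O)O1
F2 | step 7 | (3S,5S)-5-[(1R)-1-chlorobut-3-en-1-yl]-3-hydroxyoxolan-2-one | C=CC[C@@H](Cl)[C@@H]1C[C@H](O)C(=O)O1
F3 | step 7 | (3S,5S)-5-[(1R)-1-chlorobut-3-en-1-yl]-3-[(triethylsilyl)oxy]oxolan-2-one | C=CC[C@@H](Cl)[C@@H]1C[C@H](O[Si](CC)(CC)CC)C(=O)O1
F4 | step 7 | (3S,5S)-2-[(3S)-3-{[tert-butyl(dimethyl)silyl]oxy}pent-1-yn-1-yl]-5-[(1R)-1-chlorobut-3-en-1-yl]-3-[(triethylsilyl)oxy]oxolan-2-ol | C=CC[C@@H](Cl)[C@@H]1C[C@H](O[Si](CC)(CC)CC)C(O)(C#C[C@@H](O[Si](C)(C)C(C)(C)C)CC)O1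
F5 | step 7 | tert-butyl{[(3S)-1-[(2R,3S,5S)-5-[(1R)-1-chlorobut-3-en-1-yl]-3-[(triethylsilyl)oxy]oxolan-2-yl]pent-1-yn-3-yl]oxy}dimethylsilane | C=CC[C@@H](Cl)[C@@H]1C[C@H](O[Si](CC)(CC)CC)[C@@H](C#C[C@@H](O[Si](C)(C)C(C)(C)C)CC)O1
F6 | step 9 | (2R,3S,5S)-2-[(3S)-3-{[tert-butyl(dimethyl)silyl]oxy}pent-1-yn-1-yl]-5-[(1R)-1-chlorobut-3-en-1-yl]oxolan-3-yl chloromethanesulfonate | C=CC[C@@H](Cl)[C@@H]1C[C@H](OS(=O)(=O)CCl)[C@@H](C#C[C@@H](O[Si](C)(C)C(C)(C)C)CC)O1
F7 | step 12 | (4R)-4-[(2S,4R,5R)-4-bromo-5-[(1Z,3S)-3-{[tert-butyl(dimethyl)silyl]oxy}pent-1-en-1-yl]oxolan-2-yl]-4-chlorobutane-1,2-diol | OCC(O)C[C@@H](Cl)[C@@H]1C[C@@H](Br)[C@@H](/C=C\[C@@H](O[Si](C)(C)C(C)(C)C)CC)O1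
F8 | step 12 | (3R)-3-[(2S,4R,5R)-4-bromo-5-[(1Z,3S)-3-{[tert-butyl(dimethyl)silyl]oxy}pent-1-en-1-yl]oxolan-2-yl]-3-chloropropanal | O=CC[C@@H](Cl)[C@@H]1C[C@@H](Br)[C@@H](/C=C\[C@@H](O[Si](C)(C)C(C)(C)C)CC)O1
F9 | step 12 | {[(1Z,3S)-1-[(2R,3R,5S)-3-bromo-5-[(1R,3Z)-1-chloro-4-iodobut-3-en-1-yl]oxolan-2-yl]pent-1-en-3-yl]oxy}(tert-butyl)dimethylsilane | I/C=C\C[C@@H](Cl)[C@@H]1C[C@@H](Br)[C@@H](/C=C\[C@@H](O[Si](C)(C)C(C)(C)C)CC)O1
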